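(All runs are simulated with made-up constants; noise was put on by code.)

1. The product I wanted, complex with one exchanged, rose within a minute in both earlier runs and then sank, so its curve has two parts and a crossing between them.

| flask | starting complex | incoming ligand | remark | time |
|---|---|---|---|---|
| Wednesday's | 1 M | 0.74 M | run made earlier |  |
| Saturday's | 1 M | 1.7 M | run made earlier |  |
| flask | 1.0 M | 1.10 M |  | 20 min |

| run | time / min | complex with one exchanged / % | starting complex / % |
|---|---|---|---|
| Wednesday's | 0.200 | 21.7 | 70.8 |
| Wednesday's | 0.417 | 25.1 | 66.7 |
| Wednesday's | 1.00 | 25.0 | 66.9 |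
| Wednesday's | 2.00 | 23.6 | 66.1 |
| Wednesday's | 4.00 | 22.7 | 63.7 |
| Wednesday's | 10.0 | 20.0 | 58.3 |
| Wednesday's | 20.0 | 16.7 | 51.2 |
| Saturday's | 0.200 | 31.5 | 48.4 |
| Saturday's | 0.417 | 33.9 | 46.7 |
| Saturday's | 1.00 | 32.3 | 48.2 |
| Saturday's | 2.00 | 30.2 | 46.6 |
| Saturday's | 4.00 | 27.8 | 42.2 |
| Saturday's | 10.0 | 22.8 | 31.6 |
| Saturday's | 20.0 | 16.8 | 20.8 |

(scatter of a reading: 0.3 percentage points)



* the moment within 20 min at which there is most complex with one exchanged
* the amount of complex with one exchanged, in percent of the starting complex charged, at that time
* the first time at which complex with one exchanged reaches 21%, in the same percent, in min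

2. Start of the curve: I placed the flask on a straight line between the runs by charge of incoming ligand, 0.375 of the way from Wednesday's to Saturday's. That put the flask at 25.4% at 0.200 min. A straight chord from zero meets 21% at 0.165 min. Wednesday's readings climbed more slowly after their first reading than before it, so I expected that level somewhat earlier in the flask.

3. Crossing: the highest reading stood at 0.417 min on Wednesday and on Saturday. I took that time for the flask too, where the fast rise hands over to the slow fall. The same line gave a peak of 28.4%.

4. Tail: of the peak reading, 0.665 remained at the last reading on Wednesday and 0.496 on Saturday, a fall of 0.177 L mol⁻¹ with the charge of incoming ligand. The line gave this flask 0.602 as its retention, the share of the peak still present at 20 min. My end level was therefore 17.1%.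

5. The forecast gave 0.45 min, 29% and 0.11 min, its peak above mine: “The peak comes where the closing gap matches the slow decay”.

6. The flask gave 0.462 min, 29.8% and 0.0994 min, so the forecast was right within its margins.

    starting complex + incoming ligand ⇌ leaving ligand + complex with one exchanged (K = 0.900, k = 0.0850 L mol⁻¹ s⁻¹)
    complex with one exchanged + incoming ligand ⇌ leaving ligand + complex with two exchanged (K = 0.630, k = 0.210 L mol⁻¹ s⁻¹)
    leaving ligand + complex with one exchanged → side product (k = 0.00380 L mol⁻¹ s⁻¹)
    incoming ligand ⇌ dormant form (K = 1.30, k = 0.0320 s⁻¹)

7. In the flask at 20.0 min, the first exchange, taken by itself, had a relaxation half-life of 0.127 min, short against the 20 min of the run, while side product went from 1.26% at the peak to 39.9% at that time. Retention 0.602 on the peak of this flask gives 17.9%, and the flask held 17.8%.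

8. In a neighbouring flask with 1.9 M of incoming ligand, beyond Saturday's charge, the line gives a retention of 0.460, so that flask's peak of 35.0% should leave 16.1%. It held 16.3% at 20.0 min.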